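## Analysis of the target

The target is a linear phlorethol: eight benzene rings, A to H counted from the 2,4,6-trihydroxyphenyl end, joined only by seven diaryl ether oxygens and carrying twenty-one free phenolic hydroxyls. Rings B, D and F are 3,5-dihydroxy-1,4-phenylene units, with one ether oxygen on C1 (two ortho hydrogens) and one on C4 (two ortho hydroxyls). Rings C, E and G carry ether oxygens on C1 and C6, hydroxyls on C3, C4 and C5 and a single hydrogen on C2; ring H is 3,4,5-trihydroxyphenyl. There is no stereocenter and no isolable axis, so nothing stereochemical has to be set or related. The sensitive part is the polyphenol itself: pyrogallol and hydroxyhydroquinone arrays are oxidised by air, fastest in base, so all hydroxyls travel as methyl ethers and are released last. The difficulty is regiochemical placement of 28 oxygens on eight nearly identical rings and ether formation at crowded oxygens: every ether oxygen sits on a carbon with two oxygenated ortho positions, and at the B–C, D–E and F–G junctions the partner carbon also has an ortho aryloxy group. The strategy rests on ring E: C1 bears the oxygen from ring D, C2 is the only C–H, and C3 to C6 carry four further oxygens in a row. A squarate ester can supply C3 to C6 with their oxygens, and a 1-oxyvinyl unit can supply C1 with its oxygen and C2 with its hydrogen.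

## Retrosynthetic reasoning

**36 from 35.** The last operation removes twenty-one methyl groups from octamer 35. Methyl ethers survive copper couplings, organolithium reagents, 140 °C and hydrogenolysis, and cutting them last keeps the air-sensitive polyphenol out of every earlier step.

**35 from 28 and 34.** The ether bond between the C6 oxygen of ring E and C1 of ring F is cut. C1 of ring F has two ortho hydrogens and is the best electrophilic carbon in the chain, the crowded ring E oxygen becomes the nucleophile, and the cut divides the molecule five rings to three. The forward reaction is copper-catalysed arylation of hindered phenol 28 with bromide 34.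

**34 from 32.** The bromine is traced back to a C–H bond, because a bromophenol cannot be carried through copper couplings without reacting through its own halide. In 32 the C1–H of ring F is the only aromatic C–H with two ortho hydrogens. Sterically governed iridium borylation to 33 followed by bromodeboronation should therefore place the halogen there and nowhere else.

**32 from 30 and 31, and 30 from 2 and 29.** The trimer is cut at the ring F oxygen (hindered phenol 31 plus iodide 30) and then between rings G and H (iodophenol 2 plus boronic acid 29). The G–H bond has to be made by oxidative copper coupling at room temperature, which leaves the iodide of 2 untouched for the next bond. Iodophenol 2 comes from 1 by iodination ortho to the hydroxyl.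

**28 from 27 from 26.** The two para oxygens of ring E must differ: C6 free for arylation, C3 capped as a methyl ether. They leave the ring-forming step already differentiated (C3 hydroxyl, C6 silyl ether), so methylation followed by desilylation is enough.

**26 from 23 (key disconnection).** Ring E is opened at C2–C3 and traced back to cyclobutenone 23. D–E is one of the three junctions where a 2,6-dioxygenated phenol oxygen must bind a carbon that has an ortho aryloxy group. Building ring E from a four-carbon squarate unit and a two-carbon vinyl unit replaces that arylation by ring synthesis. The gain is five oxygens in place in one operation, with C3 and C6 distinguished by mechanism. The forward reaction must open the four-membered ring with the vinyl group turned toward the ketene and then close the six-membered ring.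

**23 from 22 from 19 and 20.** The bond between the carbinol carbon and the vinyl α carbon is cut, giving squarate 20 and vinyllithium 21. Direct deprotonation of an aryl vinyl ether was not adopted: the tetramer has seven ring C–H bonds flanked by two oxygens (two on ring A, two each on rings B and D, one on ring C), and these are lithiated under the conditions that an enol ether α-hydrogen needs. Vinyllithium 21 is therefore generated from stannane 19 by tin–lithium exchange, which is fast at −78 °C.

**19 from 18 from 15 from 13 and 14.** The tin is introduced by palladium-catalysed hydrostannation of ynol ether 18, which puts tin on the oxygen-bearing carbon. Ynol ether 18 comes from dichlorovinyl ether 15, and 15 from phenol 13 and trichloroethylene 14. The hindered ring D oxygen is thus bonded to the future C1 of ring E by addition to a two-carbon electrophile, not by arylation.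

**13 from 12 from 11 and 8.** The B–C ether is cut into hindered phenol 11 and iodide 8, which already carries ring D with its C4 oxygen masked as a benzyl ether. Hydrogenolysis then frees phenol 13 without touching methyl or diaryl ethers.

**8 from 2 and 7; 7 from 4 from 3.** The C–D ether is again made by oxidative coupling so that the iodide of 2 survives. Boronic acid 7 is made from bromide 4, the benzyl ether of commercial bromophenol 3.

**11 from 10 from 9 and 4.** The A–B ether is the easy case: hindered phenol 9 with the unhindered bromide 4, then hydrogenolysis.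

## Alternatives that were turned down

**Alternative 1:** Both ether bonds of ring B are cut, making ring B a hub. In the forward step the hub 2,6-dimethoxyhydroquinone A2 would be arylated in one pot under carbonate base, first at its unhindered hydroxyl by 2-fluoro-5-methoxyisophthalaldehyde A3 and then at its hindered hydroxyl by the hexamer fluoride A4, giving the octamer trialdehyde A1.
- For: it is the most convergent of the plans (1 + 1 + 6), it needs no copper and no organometallic reagent, and the formyl groups later become hydroxyls by Dakin oxidation. On convergence and operational simplicity it is stronger than the chosen route.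
- Against: the second arylation asks a hydroxyl between two methoxy groups to displace a fluoride activated by a single para formyl group and flanked by an ortho aryloxy group. One-pot sequencing needs complete discrimination between two hydroxyls and two fluorides, otherwise symmetrical products form. A4 already contains the D–E and F–G junctions, so the hardest bonds are only moved into its preparation. Three Dakin oxidations on an electron-rich octamer still follow.
- Comparison: the chosen route spends its key step on one of the hard junctions (D–E) and delivers ring E in its final oxidation pattern, with no late oxidation.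

**Alternative 2:** Ring A is cut between its ether-bearing carbon and a neighbouring hydroxyl-bearing carbon. In the forward step base would make C6 of the triketo ester A6 attack the ester carbonyl, and the resulting cyclohexanetrione would aromatise to A5, an octamer with ring A as a free triol.
- For: it is biomimetic and gives ring A unprotected. On protecting-group economy at ring A it is as good as or better than the chosen route.
- Against: C6 is the least acidic carbon of A6, and 3,5-dioxo esters close readily through oxygen to 4-hydroxy-2-pyrones. The heptamer of rings B to H must be made first, with all three hard junctions unsolved. The ring that is built is attached by the easiest ether of the molecule (hindered phenol, unhindered partner).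
- Comparison: the ring construction is spent where arylation already works. The chosen route places it at a junction where arylation is worst, and the Moore-type closure has no competing mode of ring formation.

**Alternative 3:** The C4–O bonds of rings C, E, G and H are cut back to formyl groups. In the forward step a fourfold Dakin oxidation with acidic peroxide would convert the octamer tetraaldehyde A8 into the tetraphenol A7.
- For: a formyl group para to C1 of rings C, E, G and H would let the B–C, D–E, F–G and G–H ethers be made by nucleophilic aromatic substitution of fluorides. This treats all three hard junctions uniformly and without copper, and here the alternative is stronger than the chosen route, which solves only D–E by ring synthesis and relies on copper catalysis for B–C and F–G.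
- Against: the C–D and E–F ethers are not activated and still need copper. Four aldehydes, each between two methoxy groups, must be oxidised at once on an octamer whose products are 4-alkoxyphenol-type rings prone to over-oxidation to quinones. Any incomplete conversion gives inseparable mixtures of near-identical octamers. The four fluoro aldehyde building blocks are longer to make than the phenols used here.
- Comparison: the chosen route carries every oxygen at its final oxidation level from the building blocks on, and differentiates the two para oxygens of ring E by mechanism.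

Key step: step 14

Remark on the chemistry: compounds 1, 3, 9, 14, 20, 29 and 31 are taken as purchasable; 22 and 23 are racemic and their only stereocenter disappears in step 14. "Tetramer-oxy" means the aryloxy group of phenol 13 (rings A to D), and ring positions follow the numbering of the analysis.

## Route

**Step 1**
Reactants: 1 2,3,4-trimethoxyphenol
Product: 2 6-iodo-2,3,4-trimethoxyphenol
Conditions: NIS, MeCN, 0 °C to rt, dark
Reagents that add atoms: N-iodosuccinimide, O=C1CCC(=O)N1I
Why: Electrophilic aromatic iodination; the hydroxyl is the strongest donor and its para position is blocked by the C4 methoxy group, so iodine should enter C6, ortho to the hydroxyl and para to the C3 methoxy group.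

**Step 2**
Reactants: 3 4-bromo-2,6-dimethoxyphenol
Product: 4 2-(benzyloxy)-5-bromo-1,3-dimethoxybenzene
Conditions: BnBr, K2CO3, DMF, 60 °C
Reagents that add atoms: benzyl bromide, BrCc1ccccc1
Why: Williamson ether synthesis; the hindered phenoxide meets an unhindered benzylic bromide, and the benzyl group can later be removed by hydrogenolysis without touching methyl or diaryl ethers.

**Step 3**
Reactants: 4 2-(benzyloxy)-5-bromo-1,3-dimethoxybenzene
Product: 7 [4-(benzyloxy)-3,5-dimethoxyphenyl]boronic acid, via aryllithium 5 (not isolated), via lithium aryltriisopropoxyborate 6 (not isolated)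
Conditions: n-BuLi, THF, −78 °C; B(OiPr)3, −78 °C to rt; 1 M HCl
Reagents that add atoms: triisopropyl borate, CC(C)OB(OC(C)C)OC(C)C; water, O
Why: Bromine–lithium exchange is far faster at −78 °C than ortho-lithiation or benzylic deprotonation; the aryllithium is trapped by the borate and mild acid hydrolysis should give the boronic acid.

**Step 4**
Reactants: 2 6-iodo-2,3,4-trimethoxyphenol; 7 [4-(benzyloxy)-3,5-dimethoxyphenyl]boronic acid
Product: 8 2-[4-(benzyloxy)-3,5-dimethoxyphenoxy]-1-iodo-3,4,5-trimethoxybenzene
Conditions: Cu(OAc)2, pyridine, 4 Å MS, CH2Cl2, dry air, rt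
Reagents that add atoms: none
Why: Chan–Lam–Evans oxidative coupling of a phenol with an arylboronic acid; it runs at room temperature through divalent and trivalent copper aryl species that do not insert into the carbon–iodine bond, and phenols with two ortho substituents, ortho halogens included, are known substrates. Rings C and D are joined while the iodide is kept for step 7.

**Step 5**
Reactants: 9 2,4,6-trimethoxyphenol; 4 2-(benzyloxy)-5-bromo-1,3-dimethoxybenzene
Product: 10 2-[4-(benzyloxy)-3,5-dimethoxyphenoxy]-1,3,5-trimethoxybenzene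
Conditions: CuI, picolinic acid, K3PO4, DMSO, 90 °C, argon
Reagents that add atoms: none
Why: Ullmann diaryl ether synthesis under the picolinic acid conditions developed for phenols with two ortho substituents; the bromide has two ortho hydrogens, and exclusion of air protects the very electron-rich phenoxide.

**Step 6**
Reactants: 10 2-[4-(benzyloxy)-3,5-dimethoxyphenoxy]-1,3,5-trimethoxybenzene
Product: 11 2,6-dimethoxy-4-(2,4,6-trimethoxyphenoxy)phenol
Conditions: H2 (1 atm), Pd/C, EtOAc/MeOH, rt
Reagents that add atoms: none
Why: Hydrogenolysis of a benzyl aryl ether; methyl and diaryl ethers are inert and no halogen is present.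

**Step 7**
Reactants: 11 2,6-dimethoxy-4-(2,4,6-trimethoxyphenoxy)phenol; 8 2-[4-(benzyloxy)-3,5-dimethoxyphenoxy]-1-iodo-3,4,5-trimethoxybenzene
Product: 12 2-[4-(benzyloxy)-3,5-dimethoxyphenoxy]-1-[2,6-dimethoxy-4-(2,4,6-trimethoxyphenoxy)phenoxy]-3,4,5-trimethoxybenzene (tetramer benzyl ether)
Conditions: CuI, picolinic acid, K3PO4, DMSO, 95 °C, argon
Reagents that add atoms: none
Why: Ullmann diaryl ether synthesis at the B–C junction; the ether gains three ortho substituents, which these conditions are known to tolerate for 2,6-disubstituted phenols with ortho-substituted aryl iodides, and the iodide is used because it reacts faster than a bromide.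

**Step 8**
Reactants: 12 tetramer benzyl ether
Product: 13 4-{2-[2,6-dimethoxy-4-(2,4,6-trimethoxyphenoxy)phenoxy]-4,5,6-trimethoxyphenoxy}-2,6-dimethoxyphenol (tetramer phenol)
Conditions: H2 (1 atm), Pd/C, EtOAc/MeOH, rt
Reagents that add atoms: none
Why: Hydrogenolysis of the benzyl ether frees the ring D hydroxyl; nothing else in the molecule is reducible under these conditions.

**Step 9**
Reactants: 13 tetramer phenol; 14 trichloroethylene
Product: 15 tetramer (E)-1,2-dichlorovinyl ether
Conditions: K2CO3, DMF, 70 °C
Reagents that add atoms: none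
Why: Base eliminates HCl from trichloroethylene to dichloroacetylene, to which the phenoxide adds in anti fashion; this elimination–addition is an established way to attach a two-carbon unit to phenols, and it needs no arylation at the hindered oxygen.

**Step 10**
Reactants: 15 tetramer (E)-1,2-dichlorovinyl ether
Product: 18 tetramer ethynyl ether, via chloroethynyl ether 16 (not isolated), via lithium acetylide 17 (not isolated)
Conditions: n-BuLi (2.3 equiv), THF, −78 °C to −40 °C; MeOH, −78 °C
Reagents that add atoms: none
Why: Dehydrochlorination followed by chlorine–lithium exchange is the standard route from dichlorovinyl ethers to ynol ethers; both events are fast at −78 °C, where ring lithiation is not, and the two ortho methoxy groups of ring D shield the ynol ether.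

**Step 11**
Reactants: 18 tetramer ethynyl ether
Product: 19 tributyl[1-(tetramer-oxy)vinyl]stannane
Conditions: Bu3SnH, Pd(PPh3)4, THF, 0 °C
Reagents that add atoms: tributyltin hydride, CCCC[SnH](CCCC)CCCC
Why: Syn hydrostannation catalysed by zerovalent palladium; with ynol ethers the polarisation of the triple bond directs tin to the oxygen-bearing carbon, which gives the 1-oxyvinyl stannane.

**Step 12**
Reactants: 19 tributyl[1-(tetramer-oxy)vinyl]stannane; 20 dimethyl squarate
Product: 22 racemic 4-hydroxy-2,3-dimethoxy-4-[1-(tetramer-oxy)vinyl]cyclobut-2-en-1-one, via vinyllithium 21 (not isolated)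
Conditions: n-BuLi, THF, −78 °C; then 20, −78 °C; sat. aq NH4Cl
Reagents that add atoms: none
Why: Tin–lithium exchange gives the 1-oxyvinyllithium within minutes at −78 °C, faster than any ring deprotonation, and organolithium reagents add 1,2 to one of the two equivalent carbonyls of dimethyl squarate. The new carbinol stereocenter is formed without control, which does not matter because step 14 destroys it.

**Step 13**
Reactants: 22 racemic 4-hydroxy-2,3-dimethoxy-4-[1-(tetramer-oxy)vinyl]cyclobut-2-en-1-one
Product: 23 racemic 4-(tert-butyldimethylsilyloxy)-2,3-dimethoxy-4-[1-(tetramer-oxy)vinyl]cyclobut-2-en-1-one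
Conditions: TBSOTf, 2,6-lutidine, CH2Cl2, −78 °C to 0 °C
Reagents that add atoms: tert-butyldimethylsilyl trifluoromethanesulfonate, CC(C)(C)[Si](C)(C)OS(=O)(=O)C(F)(F)F
Why: Silyl triflate with a hindered pyridine base silylates tertiary alcohols, and the buffered medium spares the enol ether; the silyl ether later marks the C6 oxygen of ring E.

**Step 14**
Reactants: 23 racemic 4-(tert-butyldimethylsilyloxy)-2,3-dimethoxy-4-[1-(tetramer-oxy)vinyl]cyclobut-2-en-1-one
Product: 26 pentamer phenol silyl ether (ring E: hydroxyl at C3, methoxy at C4 and C5, silyl ether at C6), via (Z)-dienylketene 24 (not isolated), via cyclohexadienone 25 (not isolated)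
Conditions: degassed xylene, 140 °C, argon, high dilution
Reagents that add atoms: none
Why: Moore ring expansion of a 4-alkenyl-4-silyloxycyclobutenone, a known reaction type that also tolerates 1-alkoxyalkenyl groups. Heating opens the C1–C4 bond of the cyclobutenone in a conrotatory four-electron electrocyclic reaction to the (Z)-dienylketene 24. The silyloxy donor on C4 rotates outward, so the 1-aryloxyvinyl group turns inward and ends up cis to the ketene; this torquoselectivity is the one selectivity the step needs, and the donor substituent of the substrate secures it. A six-electron disrotatory electrocyclisation then joins the ketene carbon to the vinyl CH2, which forms the C2–C3 bond of ring E and closes that six-membered carbocycle as dienone 25. Tautomerisation of 25, driven by aromatisation, should give phenol 26. Regiochemistry is fixed by connectivity: the squarate is symmetric, the ketene carbon becomes C3 with its hydroxyl, the carbinol carbon becomes C6 with its silyl ether, and the vinyl α carbon becomes C1 with the oxygen of ring D. No stereocenter is formed and the one in 23 is lost, so racemic material suffices. The silyl group cannot reach the para oxygen, so the C3 hydroxyl and the C6 ether oxygen leave the step differentiated.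

**Step 15**
Reactants: 26 pentamer phenol silyl ether
Product: 27 pentamer silyl ether (ring E: methoxy at C3, C4 and C5, silyl ether at C6)
Conditions: MeOH, PPh3, DIAD, THF, 0 °C to rt
Reagents that add atoms: methanol, CO
Why: Mitsunobu etherification of a phenol with methanol; it avoids a free phenoxide in basic solution, which could cleave or exchange the aryl silyl ether, and the C3 hydroxyl has only one ortho substituent.

**Step 16**
Reactants: 27 pentamer silyl ether
Product: 28 pentamer phenol (ring E: free hydroxyl at C6)
Conditions: TBAF, AcOH, THF, 0 °C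
Reagents that add atoms: none
Why: Fluoride cleaves aryl silyl ethers quickly; the acetic acid buffer keeps the electron-rich phenoxide from standing in base.

**Step 17**
Reactants: 2 6-iodo-2,3,4-trimethoxyphenol; 29 (3,4,5-trimethoxyphenyl)boronic acid
Product: 30 1-iodo-3,4,5-trimethoxy-2-(3,4,5-trimethoxyphenoxy)benzene
Conditions: Cu(OAc)2, pyridine, 4 Å MS, CH2Cl2, dry air, rt
Reagents that add atoms: none
Why: Chan–Lam–Evans coupling, as in step 4; the boronic acid is unhindered and the carbon–iodine bond of 2 is not touched at room temperature.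

**Step 18**
Reactants: 30 1-iodo-3,4,5-trimethoxy-2-(3,4,5-trimethoxyphenoxy)benzene; 31 2,6-dimethoxyphenol
Product: 32 1-(2,6-dimethoxyphenoxy)-3,4,5-trimethoxy-2-(3,4,5-trimethoxyphenoxy)benzene
Conditions: CuI, picolinic acid, K3PO4, DMSO, 95 °C, argon
Reagents that add atoms: none
Why: Ullmann diaryl ether synthesis of the same type as step 7; the cheap phenol can be used in excess to drive the hindered coupling.

**Step 19**
Reactants: 32 1-(2,6-dimethoxyphenoxy)-3,4,5-trimethoxy-2-(3,4,5-trimethoxyphenoxy)benzene
Product: 34 1-(4-bromo-2,6-dimethoxyphenoxy)-3,4,5-trimethoxy-2-(3,4,5-trimethoxyphenoxy)benzene, via pinacol boronate 33 (not isolated)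
Conditions: [Ir(OMe)(cod)]2, dtbpy, B2pin2, THF, 80 °C; then CuBr2, MeOH/H2O, 80 °C
Reagents that add atoms: copper dibromide, [Cu+2].[Br-].[Br-]
Why: Iridium-catalysed C–H borylation is governed by sterics and avoids C–H bonds with an ortho substituent; C1–H of ring F is the only one in 32 with two ortho hydrogens. Bromodeboronation of aryl pinacol boronates with CuBr2 in the same pot is an established sequel.

**Step 20**
Reactants: 28 pentamer phenol; 34 1-(4-bromo-2,6-dimethoxyphenoxy)-3,4,5-trimethoxy-2-(3,4,5-trimethoxyphenoxy)benzene
Product: 35 octamer henicosamethyl ether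
Conditions: CuI, picolinic acid, K3PO4, DMSO, 100 °C, argon
Reagents that add atoms: none
Why: Ullmann diaryl ether synthesis in its favourable polarity: the crowded oxygen is the nucleophile and the bromide carbon has two ortho hydrogens.

**Step 21**
Reactants: 35 octamer henicosamethyl ether
Product: 36 target octamer (CNP0206369.0)
Conditions: BBr3 (excess), CH2Cl2, −78 °C to rt; MeOH, then H2O, argon
Reagents that add atoms: none
Why: Lewis acid cleavage of aryl methyl ethers by boron tribromide; diaryl ethers are not cleaved, and work-up under argon protects the polyphenol.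

## Compound list

1 | 2,3,4-trimethoxyphenol | COc1ccc(O)c(OC)c1OC | starting material
2 | 6-iodo-2,3,4-trimethoxyphenol | COc1cc(I)c(O)c(OC)c1OC | intermediate
3 | 4-bromo-2,6-dimethoxyphenol | COc1cc(Br)cc(OC)c1O | starting material
4 | 2-(benzyloxy)-5-bromo-1,3-dimethoxybenzene | COc1cc(Br)cc(OC)c1OCc1ccccc1 | intermediate
5 | [4-(benzyloxy)-3,5-dimethoxyphenyl]lithium | [Li]c1cc(OC)c(OCc2ccccc2)c(OC)c1 | intermediate
6 | lithium [4-(benzyloxy)-3,5-dimethoxyphenyl]triisopropoxyborate | [Li+].COc1cc([B-](OC(C)C)(OC(C)C)OC(C)C)cc(OC)c1OCc1ccccc1 | intermediate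
7 | [4-(benzyloxy)-3,5-dimethoxyphenyl]boronic acid | COc1cc(B(O)O)cc(OC)c1OCc1ccccc1 | intermediate
8 | 2-[4-(benzyloxy)-3,5-dimethoxyphenoxy]-1-iodo-3,4,5-trimethoxybenzene (rings C and D, iodine on ring C C1) | COc1cc(I)c(Oc2cc(OC)c(OCc3ccccc3)c(OC)c2)c(OC)c1OC | intermediate
9 | 2,4,6-trimethoxyphenol | COc1cc(OC)c(O)c(OC)c1 | starting material
10 | 2-[4-(benzyloxy)-3,5-dimethoxyphenoxy]-1,3,5-trimethoxybenzene (rings A and B) | COc1cc(OC)c(Oc2cc(OC)c(OCc3ccccc3)c(OC)c2)c(OC)c1 | intermediate
11 | 2,6-dimethoxy-4-(2,4,6-trimethoxyphenoxy)phenol (rings A and B) | COc1cc(OC)c(Oc2cc(OC)c(O)c(OC)c2)c(OC)c1 | intermediate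
12 | tetramer benzyl ether, 2-[4-(benzyloxy)-3,5-dimethoxyphenoxy]-1-[2,6-dimethoxy-4-(2,4,6-trimethoxyphenoxy)phenoxy]-3,4,5-trimethoxybenzene | COc1cc(OC)c(Oc2cc(OC)c(Oc3cc(OC)c(OC)c(OC)c3Oc3cc(OC)c(OCc4ccccc4)c(OC)c3)c(OC)c2)c(OC)c1 | intermediate
13 | tetramer phenol, 4-{2-[2,6-dimethoxy-4-(2,4,6-trimethoxyphenoxy)phenoxy]-4,5,6-trimethoxyphenoxy}-2,6-dimethoxyphenol | COc1cc(OC)c(Oc2cc(OC)c(Oc3cc(OC)c(OC)c(OC)c3Oc3cc(OC)c(O)c(OC)c3)c(OC)c2)c(OC)c1 | intermediate
14 | trichloroethylene | ClC=C(Cl)Cl | starting material
15 | tetramer (E)-1,2-dichlorovinyl ether (13 with O–C(Cl)=CHCl in place of the hydroxyl) | COc1cc(OC)c(Oc2cc(OC)c(Oc3cc(OC)c(OC)c(OC)c3Oc3cc(OC)c(O/C(Cl)=C\Cl)c(OC)c3)c(OC)c2)c(OC)c1 | intermediate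
16 | tetramer chloroethynyl ether | COc1cc(OC)c(Oc2cc(OC)c(Oc3cc(OC)c(OC)c(OC)c3Oc3cc(OC)c(OC#CCl)c(OC)c3)c(OC)c2)c(OC)c1 | intermediate
17 | lithium acetylide of the tetramer ethynyl ether | COc1cc(OC)c(Oc2cc(OC)c(Oc3cc(OC)c(OC)c(OC)c3Oc3cc(OC)c(OC#C[Li])c(OC)c3)c(OC)c2)c(OC)c1 | intermediate
18 | tetramer ethynyl ether | COc1cc(OC)c(Oc2cc(OC)c(Oc3cc(OC)c(OC)c(OC)c3Oc3cc(OC)c(OC#C)c(OC)c3)c(OC)c2)c(OC)c1 | intermediate
19 | tributyl[1-(tetramer-oxy)vinyl]stannane | COc1cc(OC)c(Oc2cc(OC)c(Oc3cc(OC)c(OC)c(OC)c3Oc3cc(OC)c(OC(=C)[Sn](CCCC)(CCCC)CCCC)c(OC)c3)c(OC)c2)c(OC)c1 | intermediate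
20 | dimethyl squarate (3,4-dimethoxycyclobut-3-ene-1,2-dione) | COC1=C(OC)C(=O)C1=O | starting material
21 | [1-(tetramer-oxy)vinyl]lithium | COc1cc(OC)c(Oc2cc(OC)c(Oc3cc(OC)c(OC)c(OC)c3Oc3cc(OC)c(OC(=C)[Li])c(OC)c3)c(OC)c2)c(OC)c1 | intermediate
22 | racemic 4-hydroxy-2,3-dimethoxy-4-[1-(tetramer-oxy)vinyl]cyclobut-2-en-1-one | COc1cc(OC)c(Oc2cc(OC)c(Oc3cc(OC)c(OC)c(OC)c3Oc3cc(OC)c(OC(=C)C4(O)C(OC)=C(OC)C4=O)c(OC)c3)c(OC)c2)c(OC)c1 | intermediate
23 | racemic 4-(tert-butyldimethylsilyloxy)-2,3-dimethoxy-4-[1-(tetramer-oxy)vinyl]cyclobut-2-en-1-one | COc1cc(OC)c(Oc2cc(OC)c(Oc3cc(OC)c(OC)c(OC)c3Oc3cc(OC)c(OC(=C)C4(O[Si](C)(C)C(C)(C)C)C(OC)=C(OC)C4=O)c(OC)c3)c(OC)c2)c(OC)c1 | intermediate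
24 | (Z)-dienylketene, 2,3-dimethoxy-4-(tert-butyldimethylsilyloxy)-5-(tetramer-oxy)hexa-1,3,5-trien-1-one | COc1cc(OC)c(Oc2cc(OC)c(Oc3cc(OC)c(OC)c(OC)c3Oc3cc(OC)c(OC(=C)/C(O[Si](C)(C)C(C)(C)C)=C(OC)\C(OC)=C=O)c(OC)c3)c(OC)c2)c(OC)c1 | intermediate
25 | cyclohexadienone, 4-(tert-butyldimethylsilyloxy)-2,3-dimethoxy-5-(tetramer-oxy)cyclohexa-2,4-dien-1-one | COc1cc(OC)c(Oc2cc(OC)c(Oc3cc(OC)c(OC)c(OC)c3Oc3cc(OC)c(OC4=C(O[Si](C)(C)C(C)(C)C)C(OC)=C(OC)C(=O)C4)c(OC)c3)c(OC)c2)c(OC)c1 | intermediate
26 | pentamer phenol silyl ether (rings A to E; ring E hydroxyl at C3, methoxy at C4 and C5, tert-butyldimethylsilyl ether at C6) | COc1cc(OC)c(Oc2cc(OC)c(Oc3cc(OC)c(OC)c(OC)c3Oc3cc(OC)c(Oc4cc(O)c(OC)c(OC)c4O[Si](C)(C)C(C)(C)C)c(OC)c3)c(OC)c2)c(OC)c1 | intermediate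
27 | pentamer silyl ether (ring E methoxy at C3, C4 and C5, silyl ether at C6) | COc1cc(OC)c(Oc2cc(OC)c(Oc3cc(OC)c(OC)c(OC)c3Oc3cc(OC)c(Oc4cc(OC)c(OC)c(OC)c4O[Si](C)(C)C(C)(C)C)c(OC)c3)c(OC)c2)c(OC)c1 | intermediate
28 | pentamer phenol (ring E free hydroxyl at C6, all other oxygens methylated) | COc1cc(OC)c(Oc2cc(OC)c(Oc3cc(OC)c(OC)c(OC)c3Oc3cc(OC)c(Oc4cc(OC)c(OC)c(OC)c4O)c(OC)c3)c(OC)c2)c(OC)c1 | intermediate
29 | (3,4,5-trimethoxyphenyl)boronic acid | COc1cc(B(O)O)cc(OC)c1OC | starting material
30 | 1-iodo-3,4,5-trimethoxy-2-(3,4,5-trimethoxyphenoxy)benzene (rings G and H, iodine on ring G C1) | COc1cc(Oc2c(I)cc(OC)c(OC)c2OC)cc(OC)c1OC | intermediate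
31 | 2,6-dimethoxyphenol | COc1cccc(OC)c1O | starting material
32 | 1-(2,6-dimethoxyphenoxy)-3,4,5-trimethoxy-2-(3,4,5-trimethoxyphenoxy)benzene (rings F to H) | COc1cccc(OC)c1Oc1cc(OC)c(OC)c(OC)c1Oc1cc(OC)c(OC)c(OC)c1 | intermediate
33 | pinacol boronate of 32 at ring F C1 | COc1cc(B2OC(C)(C)C(C)(C)O2)cc(OC)c1Oc1cc(OC)c(OC)c(OC)c1Oc1cc(OC)c(OC)c(OC)c1 | intermediate
34 | 1-(4-bromo-2,6-dimethoxyphenoxy)-3,4,5-trimethoxy-2-(3,4,5-trimethoxyphenoxy)benzene (rings F to H, bromine on ring F C1) | COc1cc(Br)cc(OC)c1Oc1cc(OC)c(OC)c(OC)c1Oc1cc(OC)c(OC)c(OC)c1 | intermediate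
35 | octamer henicosamethyl ether (rings A to H, all twenty-one hydroxyls as methyl ethers) | COc1cc(OC)c(Oc2cc(OC)c(Oc3cc(OC)c(OC)c(OC)c3Oc3cc(OC)c(Oc4cc(OC)c(OC)c(OC)c4Oc4cc(OC)c(Oc5cc(OC)c(OC)c(OC)c5Oc5cc(OC)c(OC)c(OC)c5)c(OC)c4)c(OC)c3)c(OC)c2)c(OC)c1 | intermediate
36 | target octamer CNP0206369.0 | Oc1cc(O)c(Oc2cc(O)c(Oc3cc(O)c(O)c(O)c3Oc3cc(O)c(Oc4cc(O)c(O)c(O)c4Oc4cc(O)c(Oc5cc(O)c(O)c(O)c5Oc5cc(O)c(O)c(O)c5)c(O)c4)c(O)c3)c(O)c2)c(O)c1 | target

## Step count and least certain steps

Total step count: 21. Longest linear sequence: 15 steps (steps 2, 5, 6, 7 to 16, 20, 21, from bromophenol 3; the branch through steps 2, 3, 4 is equally long).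

**Step 14 (key step).** The six-electron closure may be slower than usual because the 2,6-dimethoxyaryloxy substituent can twist the vinyl group out of conjugation with the diene. The dienylketene would then be lost to dimerisation or to capture by adventitious nucleophiles, and traces of acid at 140 °C could cleave the enol ether before ring opening. The fallback gives up ring synthesis at the D–E junction and arylates instead. It sets out from 13 and 2: benzylation of 2 (BnBr, K2CO3, DMF) gives 2-(benzyloxy)-1-iodo-3,4,5-trimethoxybenzene F1; Ullmann coupling of F1 with 13 (CuI, picolinic acid, K3PO4, DMSO, 95 °C) gives the pentamer benzyl ether F2; hydrogenolysis (H2, Pd/C) returns to the route at 28.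

**Step 12.** The vinyllithium may be lost before it meets the squarate, by proton transfer from one of the ring C–H bonds flanked by two oxygens or by α-elimination of the aryloxide; incomplete tin–lithium exchange would leave butyllithium to add to the squarate. The fallback uses a less basic magnesium carbenoid. It sets out from 19: iododestannylation (I2, CH2Cl2, 0 °C) gives the tetramer 1-iodovinyl ether F3; iodine–magnesium exchange (i-PrMgCl·LiCl, THF, −40 °C) gives the vinylmagnesium chloride F4, which is added to 20 and returns to the route at 22.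

**Step 19.** Borylation should be selective, but during bromodeboronation CuBr2 may also brominate the electron-rich rings by electrophilic substitution, or the boronate may undergo protodeboronation. The fallback avoids the halide altogether. It sets out from 33, isolated after the borylation: cleavage of the pinacol ester (NaIO4, NH4OAc, acetone/H2O) gives the trimer boronic acid F5, which is joined to 28 by Chan–Lam–Evans coupling (Cu(OAc)2, pyridine, 4 Å MS, CH2Cl2, air) and returns to the route at 35.

**Step 20.** Arylation of the very crowded phenoxide of 28 may be slow, so that reduction of the bromide and oxidation of the phenoxide compete. The fallback changes the fragment union from five plus three to five plus one plus two. It sets out from 28: Chan–Lam–Evans coupling with the small boronic acid 7, used in excess, gives the hexamer benzyl ether F6; hydrogenolysis gives the hexamer phenol F7, a less crowded 2,6-dimethoxyphenol-type nucleophile; Ullmann coupling of F7 with iodide 30 (CuI, picolinic acid, K3PO4, DMSO) returns to the route at 35.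

**Step 21.** Cleavage of twenty-one methyl ethers may stop short, and the free polyphenol may oxidise or be lost during purification. The fallback purifies at the stage of a stable derivative. It sets out from 35: the crude product of the BBr3 treatment is acetylated (Ac2O, pyridine) to the henicosaacetate F8, which can be chromatographed and recycled if under-cleaved material is present; deacetylation of F8 (NaOMe, MeOH, argon, then acidic resin) returns to the route at 36.

## Further compounds

F1 | step 14 | 2-(benzyloxy)-1-iodo-3,4,5-trimethoxybenzene | COc1cc(I)c(OCc2ccccc2)c(OC)c1OC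
F2 | step 14 | pentamer benzyl ether (28 with benzyloxy in place of the ring E C6 hydroxyl) | COc1cc(OC)c(Oc2cc(OC)c(Oc3cc(OC)c(OC)c(OC)c3Oc3cc(OC)c(Oc4cc(OC)c(OC)c(OC)c4OCc4ccccc4)c(OC)c3)c(OC)c2)c(OC)c1
F3 | step 12 | tetramer 1-iodovinyl ether | COc1cc(OC)c(Oc2cc(OC)c(Oc3cc(OC)c(OC)c(OC)c3Oc3cc(OC)c(OC(I)=C)c(OC)c3)c(OC)c2)c(OC)c1
F4 | step 12 | [1-(tetramer-oxy)vinyl]magnesium chloride | COc1cc(OC)c(Oc2cc(OC)c(Oc3cc(OC)c(OC)c(OC)c3Oc3cc(OC)c(OC(=C)[Mg]Cl)c(OC)c3)c(OC)c2)c(OC)c1
F5 | step 19 | trimer boronic acid (32 with B(OH)2 on ring F C1) | COc1cc(B(O)O)cc(OC)c1Oc1cc(OC)c(OC)c(OC)c1Oc1cc(OC)c(OC)c(OC)c1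
F6 | step 20 | hexamer benzyl ether (rings A to F, benzyloxy on ring F C4) | COc1cc(OC)c(Oc2cc(OC)c(Oc3cc(OC)c(OC)c(OC)c3Oc3cc(OC)c(Oc4cc(OC)c(OC)c(OC)c4Oc4cc(OC)c(OCc5ccccc5)c(OC)c4)c(OC)c3)c(OC)c2)c(OC)c1
F7 | step 20 | hexamer phenol (rings A to F, free hydroxyl on ring F C4) | COc1cc(OC)c(Oc2cc(OC)c(Oc3cc(OC)c(OC)c(OC)c3Oc3cc(OC)c(Oc4cc(OC)c(OC)c(OC)c4Oc4cc(OC)c(O)c(OC)c4)c(OC)c3)c(OC)c2)c(OC)c1
F8 | step 21 | henicosaacetate of 36 | CC(=O)Oc1cc(OC(C)=O)c(Oc2cc(OC(C)=O)c(Oc3cc(OC(C)=O)c(OC(C)=O)c(OC(C)=O)c3Oc3cc(OC(C)=O)c(Oc4cc(OC(C)=O)c(OC(C)=O)c(OC(C)=O)c4Oc4cc(OC(C)=O)c(Oc5cc(OC(C)=O)c(OC(C)=O)c(OC(C)=O)c5Oc5cc(OC(C)=O)c(OC(C)=O)c(OC(C)=O)c5)c(OC(C)=O)c4)c(OC(C)=O)c3)c(OC(C)=O)c2)c(OC(C)=O)c1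
A1 | alternative 1 | octamer trialdehyde (two formyl groups on ring A, one on ring C) | COc1cc(C=O)c(Oc2cc(OC)c(Oc3cc(OC)c(C=O)c(OC)c3Oc3cc(OC)c(Oc4cc(OC)c(OC)c(OC)c4Oc4cc(OC)c(Oc5cc(OC)c(OC)c(OC)c5Oc5cc(OC)c(OC)c(OC)c5)c(OC)c4)c(OC)c3)c(OC)c2)c(C=O)c1
A2 | alternative 1 | 2,6-dimethoxyhydroquinone | COc1cc(O)cc(OC)c1O
A3 | alternative 1 | 2-fluoro-5-methoxyisophthalaldehyde | COc1cc(C=O)c(F)c(C=O)c1
A4 | alternative 1 | hexamer fluoride of rings C to H (ring C: fluorine on C1, formyl on C4) | Fc1cc(OC)c(C=O)c(OC)c1Oc1cc(OC)c(Oc2cc(OC)c(OC)c(OC)c2Oc2cc(OC)c(Oc3cc(OC)c(OC)c(OC)c3Oc3cc(OC)c(OC)c(OC)c3)c(OC)c2)c(OC)c1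
A5 | alternative 2 | octamer with ring A as free triol and rings B to H as methyl ethers | Oc1cc(O)c(Oc2cc(OC)c(Oc3cc(OC)c(OC)c(OC)c3Oc3cc(OC)c(Oc4cc(OC)c(OC)c(OC)c4Oc4cc(OC)c(Oc5cc(OC)c(OC)c(OC)c5Oc5cc(OC)c(OC)c(OC)c5)c(OC)c4)c(OC)c3)c(OC)c2)c(O)c1
A6 | alternative 2 | methyl 6-aryloxy-3,5-dioxohexanoate, aryl being rings B to H as methyl ethers | COC(=O)CC(=O)CC(=O)COc1cc(OC)c(Oc2cc(OC)c(OC)c(OC)c2Oc2cc(OC)c(Oc3cc(OC)c(OC)c(OC)c3Oc3cc(OC)c(Oc4cc(OC)c(OC)c(OC)c4Oc4cc(OC)c(OC)c(OC)c4)c(OC)c3)c(OC)c2)c(OC)c1
A7 | alternative 3 | octamer tetraphenol heptadecamethyl ether (free hydroxyl on C4 of rings C, E, G and H) | COc1cc(OC)c(Oc2cc(OC)c(Oc3cc(OC)c(O)c(OC)c3Oc3cc(OC)c(Oc4cc(OC)c(O)c(OC)c4Oc4cc(OC)c(Oc5cc(OC)c(O)c(OC)c5Oc5cc(OC)c(O)c(OC)c5)c(OC)c4)c(OC)c3)c(OC)c2)c(OC)c1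
A8 | alternative 3 | octamer tetraaldehyde (formyl on C4 of rings C, E, G and H) | COc1cc(OC)c(Oc2cc(OC)c(Oc3cc(OC)c(C=O)c(OC)c3Oc3cc(OC)c(Oc4cc(OC)c(C=O)c(OC)c4Oc4cc(OC)c(Oc5cc(OC)c(C=O)c(OC)c5Oc5cc(OC)c(C=O)c(OC)c5)c(OC)c4)c(OC)c3)c(OC)c2)c(OC)c1
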